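**Plan**

1. Numbering used throughout: ring C1 (carries the side chain), C2 (ring CH2), C3, C4 (carries CH3), C5, C6; side chain C7(=CH2)–C8–C9–C10–C11. β is the ring face of the C1 substituent. Target: 3α-OH, 4β-OH (4α-CH3), 5β-O-angeloyl, 6β-OH; (8R)-OH, (10R)-O-angeloyl.
2. Retrosynthesis: both angelates (C5–O, C10–O) and the silyl groups come off last. The side chain is cut at C8–C9 (aldol) and at the C7 methylene (aldehyde α-methylenation). The ring is cut at C2–C3 and C4–C5 together by a retro-Michael/retro-aldol.
3. Enabling feature: the C6 carbinol lies between C1 and C5. At the ketone level it makes C2 the β-carbon of an α-substituted vinyl ketone and C5 an enolisable α-alkoxy carbon. The C3/C4 glycol with the C4 methyl is hydroxyacetone (nucleophilic CH2OH carbon = C3, electrophilic carbonyl = C4).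
4. Forward: vinyl ketone 7 and hydroxyacetone give the whole cyclohexanone in a one-pot Michael/aldol annulation. Then follow C6 reduction, C3 inversion and protection; the chain grows C8 aldehyde → C7 methylene → C8–C9 aldol → C10 reduction; bis-angeloylation and desilylation finish.
5. Stereochemistry: C3 comes from the amine catalyst and is relayed to C4 (1,2-induction) and to C1 and C5 (equilibration to all-equatorial). C6 comes from equatorial hydride attack. C3 is then inverted by oxidation and hydroxyl-directed reduction (trans-diaxial glycol). C8 comes from a (−)-Ipc2B aldol and C10 from a CBS reduction.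

Key step: step 4

Remark (assumption): the sense of induction at C3 in step 4 is taken from the acid-directed enamine model established for proline-type catalysis of hydroxyacetone (L-series gives 3S, so the D-series catalyst is used for 3R).

**Step 1**
Reactants: 1 3-bromobut-3-en-1-ol
Product: 2 [(3-bromobut-3-en-1-yl)oxy](tert-butyl)dimethylsilane
Conditions: t-BuMe2SiCl, imidazole, CH2Cl2, rt
Reagents that add atoms: tert-butyldimethylsilyl chloride, CC(C)(C)[Si](C)(C)Cl
Why: Imidazole-promoted silyl ether formation masks the primary hydroxyl for the later halogen–lithium exchange.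

**Step 2**
Reactants: 3 2-chloro-N-methoxy-N-methylacetamide; 4 4-methoxybenzyl alcohol
Product: 5 N-methoxy-2-[(4-methoxybenzyl)oxy]-N-methylacetamide
Conditions: NaH, n-Bu4NI (cat.), THF, 0 °C to rt
Reagents that add atoms: none
Why: Williamson ether synthesis; the alkoxide should displace the primary α-chloride, while the Weinreb amide carbonyl resists alkoxide attack.

**Step 3**
Reactants: 2 bromoalkene silyl ether; 5 Weinreb amide
Product: 7 5-(tert-butyldimethylsilyloxy)-1-[(4-methoxybenzyl)oxy]-3-methylidenepentan-2-one, via alkenyllithium 6 (not isolated)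
Conditions: t-BuLi (2.1 equiv), Et2O, −78 °C; then 5, −78 to 0 °C; aq. NH4Cl
Reagents that add atoms: none
Why: Bromine–lithium exchange followed by Weinreb ketone synthesis; the chelated tetrahedral adduct should release the α-substituted vinyl ketone only on work-up, so no over-addition occurs.

**Step 4**
Reactants: 7 vinyl ketone; 8 hydroxyacetone
Product: 10 all-cis ketol (C6 ketone; 1β-[2-(TBSO)ethyl], 3β-OH, 4β-OH, 4α-CH3, 5β-OPMB), via Michael adduct 9 (not isolated)
Conditions: (R)-5-(pyrrolidin-2-yl)-1H-tetrazole (20 mol %), 8 (5 equiv), DMSO, rt; then DBU (0.3 equiv), 0 °C to rt, one pot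
Reagents that add atoms: none
Why: The catalyst condenses with hydroxyacetone to the enamine at the hydroxylated carbon, which adds to the unsubstituted enone terminus C2 of 7 (Michael addition, C2–C3) to give 1,5-diketone 9, and DBU then enolises the α-alkoxy position C5 of the C6 ketone so that this enolate adds to the C4 methyl ketone (intramolecular aldol, C4–C5). The closest known reaction type is the amine-catalysed asymmetric Michael/aldol (Robinson-type) annulation of a ketone with a vinyl ketone stopped at the ketol, joined to the known enamine chemistry of hydroxyacetone. The single ring closes by a 6-(enolendo)-exo-trig aldol through a chair. C3 is set by the catalyst (acid-directed attack on one enamine face, the D-configured catalyst should give 3R), C4 by 1,2-induction from C3 in the chair with the methyl equatorial and the C3–O bond anti to the incoming enolate (polar Felkin–Anh), and C1 and C5, both α to the C6 ketone, by base equilibration to the all-equatorial arrangement. The step needs donor regioselectivity (the hydroxyl stabilises the more substituted enamine), acceptor regioselectivity (only C2 is electrophilic) and the right enol partner for closure (C5–H is more acidic than the C4 methyl hydrogens, and closure from that methyl onto the hindered C6 ketone should be slower), while mild base and low temperature should prevent dehydration. The ketol has C1, C4 and C5 as in the target and C3 epimeric, which steps 6 and 7 correct.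

**Step 5**
Reactants: 10 all-cis ketol
Product: 11 3-epi-triol (3β-OH, 4β-OH, 6β-OH)
Conditions: LiBH(s-Bu)3 (3.5 equiv), THF, −78 °C; then aq. NaOH, H2O2
Reagents that add atoms: none
Why: Bulky trialkylborohydride reduction of a 2,6-diequatorially substituted cyclohexanone; hydride should enter from the equatorial α side (the β face is blocked by the axial C4–O group) and give the axial 6β-alcohol.

**Step 6**
Reactants: 11 3-epi-triol
Product: 12 3-keto diol (C3 ketone, 4β-OH, 6β-OH)
Conditions: [(neocuproine)Pd(OAc)]2(OTf)2 (5 mol %; neocuproine = 2,9-dimethyl-1,10-phenanthroline), 1,4-benzoquinone, MeCN/H2O, rt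
Reagents that add atoms: none
Why: Chelation-controlled alcohol oxidation by the cationic palladium acetate catalyst, which binds vicinal diols and should dehydrogenate only the secondary C3 carbinol of the cis C3/C4 glycol and not the isolated, hindered C6–OH; the C3 centre has done its relay job and is erased.

**Step 7**
Reactants: 12 3-keto diol
Product: 13 triol (3α-OH, 4β-OH, 6β-OH)
Conditions: Me4NBH(OAc)3 (5 equiv), MeCN/AcOH (1:1), −30 °C
Reagents that add atoms: none
Why: Hydroxyl-directed (Evans–Saksena) reduction; the axial 4β-OH should exchange onto boron and deliver hydride to the β face of the C3 ketone, setting the axial 3α-OH trans-diaxial to 4β-OH.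

**Step 8**
Reactants: 13 triol
Product: 14 3,6-bis-O-TBS ether (4-OH free)
Conditions: t-BuMe2SiOTf (2.4 equiv), 2,6-lutidine, CH2Cl2, −78 to 0 °C
Reagents that add atoms: tert-butyldimethylsilyl triflate, CC(C)(C)[Si](C)(C)OS(=O)(=O)C(F)(F)F
Why: Silyl triflate silylation of the two secondary axial alcohols; the tertiary C4–OH, flanked on both sides, should stay free.

**Step 9**
Reactants: 14 tris-silyl ether
Product: 15 primary alcohol (C8–OH)
Conditions: HF·pyridine, pyridine, THF, 0 °C
Reagents that add atoms: none
Why: Selective desilylation; a primary TBS ether is cleaved much faster than hindered secondary ones under buffered HF·pyridine.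

**Step 10**
Reactants: 15 primary alcohol
Product: 16 aldehyde (C8)
Conditions: Dess–Martin periodinane, NaHCO3, CH2Cl2, 0 °C to rt
Reagents that add atoms: none
Why: Dess–Martin oxidation of the only oxidisable hydroxyl; the tertiary C4–OH is inert.

**Step 11**
Reactants: 16 aldehyde
Product: 17 enal (C7 methylidene, C8 aldehyde)
Conditions: 37 % aq. CH2O, pyrrolidine (10 mol %), EtCO2H (10 mol %), i-PrOH, 45 °C
Reagents that add atoms: formaldehyde, C=O
Why: Amine/acid-catalysed α-methylenation of an aldehyde (Mannich condensation–elimination) should install the C7 exocyclic methylene as a 2-substituted acrolein without touching C1.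

**Step 12**
Reactants: 18 3-hydroxy-3-methylbutan-2-one
Product: 19 3-methyl-3-(triethylsilyloxy)butan-2-one
Conditions: Et3SiOTf, 2,6-lutidine, CH2Cl2, 0 °C
Reagents that add atoms: triethylsilyl triflate, CC[Si](CC)(CC)OS(=O)(=O)C(F)(F)F
Why: Silyl triflate silylation of a tertiary alcohol protects the future C11–OH.

**Step 13**
Reactants: 17 enal; 19 methyl ketone
Product: 21 (8R)-β-hydroxy ketone (C8–OH, C10 ketone, C11–OTES), via boron enolate 20 (not isolated)
Conditions: 19, (−)-Ipc2BCl, Et3N, Et2O, −78 to 0 °C; then 17, −78 to −20 °C; then pH 7 buffer, MeOH, H2O2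
Reagents that add atoms: none
Why: Paterson boron aldol of a methyl ketone; the (−)-Ipc2B enolate should add to the Re face of the enal under reagent control through a cyclic transition state and set 8R.

**Step 14**
Reactants: 21 β-hydroxy ketone
Product: 22 8-O-TES ether
Conditions: Et3SiCl, imidazole, DMF, 0 °C
Reagents that add atoms: chlorotriethylsilane, CC[Si](CC)(CC)Cl
Why: Silyl chloride/imidazole silylation should take the secondary allylic C8–OH and leave the tertiary C4–OH, so that C8–OH stays masked when the second carbinol is made.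

**Step 15**
Reactants: 22 ketone
Product: 23 (10R)-alcohol
Conditions: (S)-1-methyl-3,3-diphenyltetrahydro-1H,3H-pyrrolo[1,2-c][1,3,2]oxazaborole (0.5 equiv), catecholborane (3 equiv), toluene, −78 to −40 °C
Reagents that add atoms: none
Why: Corey–Bakshi–Shibata reduction; with the (S)-oxazaborolidine the tertiary C11 acts as the large group and hydride should arrive to give 10R (8,10-anti), while catecholborane spares the 1,1-disubstituted alkene.

**Step 16**
Reactants: 23 PMB ether
Product: 24 5,10-diol
Conditions: DDQ, CH2Cl2/pH 7 phosphate buffer (10:1), 0 °C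
Reagents that add atoms: none
Why: Oxidative cleavage of the p-methoxybenzyl ether by DDQ; in wet solvent water should intercept the oxocarbenium ion before the neighbouring C4–OH can, and silyl ethers and the alkene are inert.

**Step 17**
Reactants: 24 5,10-diol; 25 angelic acid
Product: 27 5,10-bis-angelate (silyl protected), via mixed anhydride 26 (not isolated)
Conditions: 25 (6 equiv), 2,4,6-trichlorobenzoyl chloride, Et3N, toluene, rt; then 24, 75 °C
Reagents that add atoms: none
Why: Yamaguchi-type esterification through the mixed anhydride, run hot without a nucleophilic catalyst, which is the known way to make (Z)-2-methylbut-2-enoates without Z-to-E isomerisation; only the two secondary hydroxyls (C5, C10) should be acylated, not the tertiary C4–OH.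

**Step 18**
Reactants: 27 bis-angelate
Product: 28 target compound CNP0108485.1
Conditions: HF·pyridine, pyridine, THF, 0 °C to rt
Reagents that add atoms: none
Why: Fluoride-mediated global desilylation under buffered, weakly acidic conditions should remove the TBS and TES ethers without cleaving, migrating or isomerising the angelates.

**Compound list**

1 | 3-bromobut-3-en-1-ol | C=C(Br)CCO | starting material
2 | [(3-bromobut-3-en-1-yl)oxy](tert-butyl)dimethylsilane | C=C(Br)CCO[Si](C)(C)C(C)(C)C | intermediate
3 | 2-chloro-N-methoxy-N-methylacetamide | CON(C)C(=O)CCl | starting material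
4 | 4-methoxybenzyl alcohol | COc1ccc(CO)cc1 | starting material
5 | N-methoxy-2-[(4-methoxybenzyl)oxy]-N-methylacetamide | CON(C)C(=O)COCc1ccc(OC)cc1 | intermediate
6 | [4-(tert-butyldimethylsilyloxy)but-1-en-2-yl]lithium | [Li]C(=C)CCO[Si](C)(C)C(C)(C)C | intermediate
7 | 5-(tert-butyldimethylsilyloxy)-1-[(4-methoxybenzyl)oxy]-3-methylidenepentan-2-one | C=C(CCO[Si](C)(C)C(C)(C)C)C(=O)COCc1ccc(OC)cc1 | intermediate
8 | hydroxyacetone (1-hydroxypropan-2-one) | CC(=O)CO | starting material
9 | (5R)-5-hydroxy-1-[(4-methoxybenzyl)oxy]-3-[2-(tert-butyldimethylsilyloxy)ethyl]heptane-2,6-dione (chain carbon 3, the future ring C1, unassigned) | CC(=O)[C@H](O)CC(CCO[Si](C)(C)C(C)(C)C)C(=O)COCc1ccc(OC)cc1 | intermediate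
10 | all-cis ketol: C6 ketone, 1β-[2-(TBSO)ethyl], 3β-OH, 4β-OH, 4α-CH3, 5β-OPMB | CC(C)(C)[Si](C)(C)OCC[C@H]1C[C@@H](O)[C@@](C)(O)[C@@H](OCc2ccc(OC)cc2)C1=O | intermediate
11 | 3-epi-triol: as 10 with 6β-OH | CC(C)(C)[Si](C)(C)OCC[C@H]1C[C@@H](O)[C@@](C)(O)[C@@H](OCc2ccc(OC)cc2)[C@H]1O | intermediate
12 | 3-keto diol: C3 ketone, 4β-OH, 6β-OH | CC(C)(C)[Si](C)(C)OCC[C@H]1CC(=O)[C@@](C)(O)[C@@H](OCc2ccc(OC)cc2)[C@H]1O | intermediate
13 | triol: 3α-OH, 4β-OH, 6β-OH | CC(C)(C)[Si](C)(C)OCC[C@H]1C[C@H](O)[C@@](C)(O)[C@@H](OCc2ccc(OC)cc2)[C@H]1O | intermediate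
14 | 3,6-bis-O-TBS ether of 13 (4-OH free, primary OTBS) | CC(C)(C)[Si](C)(C)OCC[C@H]1C[C@H](O[Si](C)(C)C(C)(C)C)[C@@](C)(O)[C@@H](OCc2ccc(OC)cc2)[C@H]1O[Si](C)(C)C(C)(C)C | intermediate
15 | primary alcohol: 1β-(2-hydroxyethyl), 3α,6β-bis-OTBS, 4β-OH, 5β-OPMB | OCC[C@H]1C[C@H](O[Si](C)(C)C(C)(C)C)[C@@](C)(O)[C@@H](OCc2ccc(OC)cc2)[C@H]1O[Si](C)(C)C(C)(C)C | intermediate
16 | aldehyde: 1β-(2-oxoethyl), otherwise as 15 | O=CC[C@H]1C[C@H](O[Si](C)(C)C(C)(C)C)[C@@](C)(O)[C@@H](OCc2ccc(OC)cc2)[C@H]1O[Si](C)(C)C(C)(C)C | intermediate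
17 | enal: 1β-(3-oxoprop-1-en-2-yl), otherwise as 15 | C=C(C=O)[C@H]1C[C@H](O[Si](C)(C)C(C)(C)C)[C@@](C)(O)[C@@H](OCc2ccc(OC)cc2)[C@H]1O[Si](C)(C)C(C)(C)C | intermediate
18 | 3-hydroxy-3-methylbutan-2-one | CC(=O)C(C)(C)O | starting material
19 | 3-methyl-3-(triethylsilyloxy)butan-2-one | CC(=O)C(C)(C)O[Si](CC)(CC)CC | intermediate
20 | diisopinocampheylboron enolate of 19 (Ipc from (+)-α-pinene) | C=C(OB([C@@H]1C[C@@H]2C[C@H]([C@H]1C)C2(C)C)[C@@H]1C[C@@H]2C[C@H]([C@H]1C)C2(C)C)C(C)(C)O[Si](CC)(CC)CC | intermediate
21 | (8R)-aldol: C8–OH, C10 ketone, C11–OTES; ring as in 15 | C=C([C@H](O)CC(=O)C(C)(C)O[Si](CC)(CC)CC)[C@H]1C[C@H](O[Si](C)(C)C(C)(C)C)[C@@](C)(O)[C@@H](OCc2ccc(OC)cc2)[C@H]1O[Si](C)(C)C(C)(C)C | intermediate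
22 | 8-O-TES ether of 21 | C=C([C@H](O[Si](CC)(CC)CC)CC(=O)C(C)(C)O[Si](CC)(CC)CC)[C@H]1C[C@H](O[Si](C)(C)C(C)(C)C)[C@@](C)(O)[C@@H](OCc2ccc(OC)cc2)[C@H]1O[Si](C)(C)C(C)(C)C | intermediate
23 | (8R,10R)-alcohol: C10–OH, C8–OTES, C11–OTES, 5β-OPMB | C=C([C@H](O[Si](CC)(CC)CC)C[C@@H](O)C(C)(C)O[Si](CC)(CC)CC)[C@H]1C[C@H](O[Si](C)(C)C(C)(C)C)[C@@](C)(O)[C@@H](OCc2ccc(OC)cc2)[C@H]1O[Si](C)(C)C(C)(C)C | intermediate
24 | 5,10-diol (C5–OH, C10–OH, C4–OH free; C3, C6 OTBS; C8, C11 OTES) | C=C([C@H](O[Si](CC)(CC)CC)C[C@@H](O)C(C)(C)O[Si](CC)(CC)CC)[C@H]1C[C@H](O[Si](C)(C)C(C)(C)C)[C@@](C)(O)[C@@H](O)[C@H]1O[Si](C)(C)C(C)(C)C | intermediate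
25 | angelic acid ((Z)-2-methylbut-2-enoic acid) | C/C=C(/C)C(=O)O | starting material
26 | angelic 2,4,6-trichlorobenzoic anhydride | C/C=C(/C)C(=O)OC(=O)c1c(Cl)cc(Cl)cc1Cl | intermediate
27 | 5,10-bis-angelate of 24 | C=C([C@H](O[Si](CC)(CC)CC)C[C@@H](OC(=O)/C(C)=C\C)C(C)(C)O[Si](CC)(CC)CC)[C@H]1C[C@H](O[Si](C)(C)C(C)(C)C)[C@@](C)(O)[C@@H](OC(=O)/C(C)=C\C)[C@H]1O[Si](C)(C)C(C)(C)C | intermediate
28 | CNP0108485.1 | C=C([C@H](O)C[C@@H](OC(=O)/C(C)=C\C)C(C)(C)O)[C@H]1C[C@H](O)[C@@](C)(O)[C@@H](OC(=O)/C(C)=C\C)[C@H]1O | target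

**Count**

Total steps: 18. Longest linear sequence: 16 (steps 1, 3–11, 13–18); steps 2 and 12 make side fragments.

**Steps most likely to fail**

1. Step 4. What may go wrong: low enantioselectivity in the Michael stage, ring closure from the wrong enol partner (C4 methyl onto the C6 ketone), or epimerisation at C3 in the open diketone before closure. Fallback, setting out from 7 and 8 and returning at 10: the annulation is run without asymmetric induction (pyrrolidine/AcOH as in a Stork enamine Michael addition, then DBU) to give the racemic all-cis ketol F1. Candida antarctica lipase B with vinyl acetate should then acylate the (3R)-alcohol selectively (Kazlauskas rule, large C4 against medium C2) to the 3-O-acetate F2. F2 is separated from the unreacted antipode and cleaved with K2CO3 in MeOH at 0 °C to return 10.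

2. Step 6. What may go wrong: incomplete site selectivity of the oxidation (attack at C6–OH), over-oxidation or glycol cleavage. Fallback, setting out from 11 and returning at 13 without passing 12: Mitsunobu inversion at the less hindered equatorial C3–OH (4-nitrobenzoic acid, PPh3, diisopropyl azodicarboxylate, toluene) gives the inverted 3α-(4-nitrobenzoate) F3. Methanolysis (K2CO3, MeOH) then gives 13, so that substitution with inversion replaces the redox pair of steps 6 and 7.

3. Step 17. What may go wrong: Z-to-E isomerisation of the angeloyl unit during activation, or incomplete acylation of the two hindered carbinols. Fallback, setting out from 24 and returning at 27: both hydroxyls are esterified with the non-isomerisable 2-(diphenoxyphosphoryl)propanoic acid (EDC, DMAP, CH2Cl2) to the 5,10-bis(phosphonopropanoate) F4. A Z-selective Horner–Wadsworth–Emmons reaction of the Ando type with acetaldehyde (NaI, DBU, THF, 0 °C) then builds both (Z)-2-methylbut-2-enoates on the molecule and gives 27.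

**Further compounds**

F1 | step 4 | racemic all-cis ketol (racemate of 10, one enantiomer drawn) | CC(C)(C)[Si](C)(C)OCC[C@H]1C[C@@H](O)[C@@](C)(O)[C@@H](OCc2ccc(OC)cc2)C1=O
F2 | step 4 | 3-O-acetate of 10 (3R) | CC(C)(C)[Si](C)(C)OCC[C@H]1C[C@@H](OC(C)=O)[C@@](C)(O)[C@@H](OCc2ccc(OC)cc2)C1=O
F3 | step 6 | 3α-(4-nitrobenzoate) of 13 | CC(C)(C)[Si](C)(C)OCC[C@H]1C[C@H](OC(=O)c2ccc(cc2)[N+](=O)[O-])[C@@](C)(O)[C@@H](OCc2ccc(OC)cc2)[C@H]1O
F4 | step 17 | 5,10-bis[2-(diphenoxyphosphoryl)propanoate] of 24 | C=C([C@H](O[Si](CC)(CC)CC)C[C@@H](OC(=O)C(C)P(=O)(Oc2ccccc2)Oc2ccccc2)C(C)(C)O[Si](CC)(CC)CC)[C@H]1C[C@H](O[Si](C)(C)C(C)(C)C)[C@@](C)(O)[C@@H](OC(=O)C(C)P(=O)(Oc2ccccc2)Oc2ccccc2)[C@H]1O[Si](C)(C)C(C)(C)C
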